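Numbering: labdane numbering is used throughout (decalin C1–C10, C17 = methyl on C8, C20 = methyl on C10, side chain C11–C16).

**Plan**

1. Cuts: C7=O and C8–OH go back to a C7=C8 alkene (α-epoxide, trans-diaxial hydrolysis, oxidation). The lactone O16–C15(=O) goes back to a C15/C16 diol and C11–C12 to a cis alkene. The oxolane O–C9 bond is cut and O is re-attached to C12. C12=C13 is cut by HWE olefination, and the decalin is (+)-sclareolide.
2. Key idea: the oxolane (O, C9, C11, C12, C13) is not closed as a five-ring. It grows from the oxirane (O, C12, C13) of a dienyl oxirane by a copper-catalysed 1,3-shift of O from C12 to C9 (3 → 5 ring atoms), which gives the 2,5-dihydrofuran.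
3. Enabling feature: the ring O bridges C13 (its CH2O and CH2C arms make it the epoxide of an allylic alcohol) and C9 (flanked by quaternary C10 and by C8/C7, which need oxygen later). With C7=C8 and C9=C11 in place, C9 is the tertiary mid-point of a C12–C11–C9–C8–C7 pentadienyl cation, where so hindered a C–O bond can form.
4. Forward order: sclareolide → C9=C11 butenolide → lactol → ring-B dienal → HWE chain (C13–C16) → allylic alcohol → oxirane → dihydrofuran (first spiro ring) → oxolane → ring-B oxidation → lactone (second spiro ring) → ketone.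
5. Stereochemistry: C5 and C10 come from sclareolide. C13 comes from Sharpless epoxidation and is kept because C13–O is never broken. C9 comes from axial α-face capture anti to C20. C8 (and transient C7) come from α-epoxidation and Fürst–Plattner opening by water.

Key step: step 8

Remark on the chemistry: the C9=C11 geometry of 6 and 10–12 is drawn as inherited from butenolide 4 (C12 syn to C8). It has no consequence, because C9 becomes sp3 in step 8.

**Route**

Step 1
Reactants: 1 (+)-sclareolide
Product: 4 butenolide (9(11)-didehydrosclareolide), via 11α-phenylselenide 2 (not isolated), via selenoxide 3 (not isolated)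
Conditions: LDA, THF, −78 °C; PhSeBr; then 30% H2O2, 0 °C → rt
Reagents that add atoms: none
Why: Selenoxide syn-elimination: the lactone enolate is selenenylated on the open α face of C11, so the selenoxide lies syn to the axial 9α-H and can only eliminate to the C9=C11 butenolide, while C5, C8 and C10 stay untouched.

Step 2
Reactants: 4 butenolide
Product: 5 lactol (8α,12-epoxy-13,14,15,16-tetranorlabd-9(11)-en-12-ol, anomer mixture)
Conditions: DIBAL-H (1.1 equiv), CH2Cl2, −78 °C; Rochelle salt
Reagents that add atoms: none
Why: Partial lactone reduction with DIBAL-H stops at the aluminium hemiacetal at low temperature, and the new anomeric centre is irrelevant because it is lost in step 3.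

Step 3
Reactants: 5 lactol
Product: 6 dienal ((9(11)E)-13,14,15,16-tetranorlabda-7,9(11)-dien-12-al)
Conditions: p-TsOH·H2O (5 mol %), benzene, 4 Å MS, BHT, 50 °C
Reagents that add atoms: none
Why: Acid-catalysed E1 dehydration: the ring-O-protonated lactol ionises at the tertiary allylic C8–O bond, the C8–C9–C11 allyl cation loses H-7 and the aldehyde hydrate collapses to the conjugated dienal, with equilibrating conditions favouring the trisubstituted endocyclic C7=C8 over C8=C17.

Step 4
Reactants: 7 triethyl phosphonoacetate; 8 (2-bromoethoxy)(tert-butyl)dimethylsilane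
Product: 9 ethyl 4-(tert-butyldimethylsilyloxy)-2-(diethoxyphosphoryl)butanoate (racemic)
Conditions: NaH, THF–DMF, 0 °C; 8, NaI (cat.), 60 °C
Reagents that add atoms: none
Why: SN2 alkylation of the stabilised phosphonoacetate anion with a primary bromide brings in C14–C15 with O15 already masked.

Step 5
Reactants: 6 dienal; 9 phosphonate
Product: 10 ethyl (9(11)E,12E)-15-(tert-butyldimethylsilyloxy)labda-7,9(11),12-trien-16-oate
Conditions: NaH, THF, 0 °C; then 6, −20 °C → rt
Reagents that add atoms: none
Why: Horner–Wadsworth–Emmons olefination with an α-alkyl phosphonoacetate should favour the 12E enoate (ester anti to C11), and any 12Z isomer is epoxidised on the same C13 face in step 7 and converges at 13, where C12 is sp2 again.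

Step 6
Reactants: 10 trienoate
Product: 11 (9(11)E,12E)-15-(tert-butyldimethylsilyloxy)labda-7,9(11),12-trien-16-ol
Conditions: DIBAL-H (2.3 equiv), CH2Cl2, −78 °C; Rochelle salt
Reagents that add atoms: none
Why: 1,2-Reduction of the conjugated ester by DIBAL-H gives the allylic alcohol that directs the next step, while the silyl ether and the triene are inert.

Step 7
Reactants: 11 trienol
Product: 12 dienyl oxirane ((12S,13S)-12,13-epoxy-15-(tert-butyldimethylsilyloxy)labda-7,9(11)-dien-16-ol)
Conditions: Ti(OiPr)4 (10 mol %), L-(+)-DIPT (12 mol %), TBHP (decane), 4 Å MS, CH2Cl2, −30 °C; cold work-up over Et3N, used crude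
Reagents that add atoms: tert-butyl hydroperoxide, CC(C)(C)OO
Why: Sharpless asymmetric epoxidation: only C12=C13 carries an allylic OH, and with L-(+)-tartrate oxygen is delivered to the face that makes C13 and C12 both S, as for other (E)-2,3-disubstituted allylic alcohols, so the reagent and not the remote decalin sets C13.

Step 8
Reactants: 12 dienyl oxirane
Product: 13 spiro-2,5-dihydrofuran (9α,13-epoxy-15-(tert-butyldimethylsilyloxy)labda-7,11-dien-16-ol, C13 arranged as in the target, 13R by CIP here)
Conditions: Cu(hfacac)2 (5 mol %), PhMe, 60 °C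
Reagents that add atoms: none
Why: Cu(II) binds the oxirane oxygen (chelated through the C16 hydroxyl) and the allylic C12–O bond ionises or adds to copper, leaving a copper alkoxide on C13 and a C12–C11–C9–C8–C7 pentadienyl cation (or σ-allyl copper) with much of its charge on tertiary C9; in the s-cis C11–C12 rotamer the alkoxide recombines at C9, so O moves 1,3 from C12 to C9 and the oxirane (O, C12, C13) grows by C11 and C9 into the dihydrofuran. The closest known reaction is the Cu(hfacac)2-catalysed ring expansion of vinyl oxiranes to 2,5-dihydrofurans. The one ring closure is a 5-endo-trig capture of the allyl cation terminus (equivalently, C–O reductive elimination from a six-membered oxacupracycle). C13 keeps the configuration of step 7 because its C–O bond is never broken, C12 becomes sp2, and the new C9 centre is set by the decalin: O adds axially on the α face, anti to the axial C20 methyl, which leaves C11 equatorial (β). Three selectivities are needed: cleavage of C12–O and not C13–O (only C12 is allylic), capture at C9 and not C7 (five- against seven-membered ring), and capture by the alkoxide and not by the neutral C16 OH (anion and five-ring against alcohol and six-ring).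

Step 9
Reactants: 13 spiro-2,5-dihydrofuran
Product: 14 (13S)-9α,13-epoxy-15-(tert-butyldimethylsilyloxy)labd-7-en-16-ol
Conditions: 2-nitrobenzenesulfonyl hydrazide (excess), Et3N, THF–iPrOH, rt
Reagents that add atoms: none
Why: Diimide reduction transfers H2 concertedly to the cis-disubstituted C11=C12 bond and spares the trisubstituted C7=C8 bond, and being neutral and metal-free it avoids hydrogenolysis or ionisation of the bis-allylic C9–O bond.

Step 10
Reactants: 14 oxolane alkene
Product: 15 7α,8α:9α,13-diepoxy-15-(tert-butyldimethylsilyloxy)labdan-16-ol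
Conditions: DMDO, acetone, −20 → 0 °C
Reagents that add atoms: dimethyldioxirane, CC1(C)OO1
Why: Neutral dioxirane epoxidation of the only remaining alkene should occur from the α face, because the β face of C8 is screened by the syn-axial C20 methyl, and this sets the 7α,8α-epoxide.

Step 11
Reactants: 15 epoxide
Product: 16 tetraol (9α,13-epoxylabdane-7α,8β,15,16-tetraol)
Conditions: HClO4 (cat., 0.5 M aq), THF–H2O, 0 °C → rt
Reagents that add atoms: water, O
Why: Acid-catalysed epoxide hydrolysis under the Fürst–Plattner rule: water attacks tertiary C8 from the β face (trans-diaxial and Markovnikov), which inverts C8 to 8β-OH/8α-Me and leaves 7α-OH, while the primary TBS ether is hydrolysed in the same medium.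

Step 12
Reactants: 16 tetraol
Product: 19 (13S)-9α,13-epoxy-7α,8β-dihydroxylabdan-16,15-olide, via hydroxy aldehyde 17 (not isolated), via lactol 18 (not isolated)
Conditions: TEMPO (10 mol %), PhI(OAc)2 (2.2 equiv), CH2Cl2, rt
Reagents that add atoms: none
Why: Nitroxyl-catalysed oxidative lactonisation: the oxoammonium ion oxidises the unhindered C15 alcohol faster than the neopentyl C16 or the axial C7 alcohol, the aldehyde closes on O16 and the lactol is oxidised on to the C15 lactone, while the trans-diaxial 7,8-diol cannot chelate iodine(III) and so is not cleaved.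

Step 13
Reactants: 19 dihydroxy lactone
Product: 20 target, (13S)-9α,13-epoxy-8β-hydroxy-7-oxolabdan-16,15-olide (CNP0208728.2)
Conditions: Dess–Martin periodinane, CH2Cl2, 0 °C → rt
Reagents that add atoms: none
Why: Dess–Martin oxidation of the only secondary alcohol gives the C7 ketone beside the untouched tertiary 8β-OH, and no stereocentre can epimerise because C8 is fully substituted.

**Compound list**

1 | (+)-sclareolide | CC1(C)CCC[C@@]2(C)[C@H]1CC[C@@]3(C)OC(=O)C[C@H]23 | starting material
2 | 11α-(phenylselanyl)sclareolide | CC1(C)CCC[C@@]2(C)[C@H]1CC[C@@]3(C)OC(=O)[C@@H]([Se]c4ccccc4)[C@H]23 | intermediate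
3 | 11α-(phenylseleninyl)sclareolide (selenoxide, Se epimers) | CC1(C)CCC[C@@]2(C)[C@H]1CC[C@@]3(C)OC(=O)[C@@H]([Se](=O)c4ccccc4)[C@H]23 | intermediate
4 | 9(11)-didehydrosclareolide (butenolide) | CC1(C)CCC[C@@]2(C)[C@H]1CC[C@@]3(C)OC(=O)C=C23 | intermediate
5 | 8α,12-epoxy-13,14,15,16-tetranorlabd-9(11)-en-12-ol (lactol, anomers) | CC1(C)CCC[C@@]2(C)[C@H]1CC[C@@]3(C)OC(O)C=C23 | intermediate
6 | (9(11)E)-13,14,15,16-tetranorlabda-7,9(11)-dien-12-al | CC1(C)CCC[C@@]2(C)[C@H]1CC=C(C)/C2=C\C=O | intermediate
7 | triethyl phosphonoacetate | CCOC(=O)CP(=O)(OCC)OCC | starting material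
8 | (2-bromoethoxy)(tert-butyl)dimethylsilane | BrCCO[Si](C)(C)C(C)(C)C | starting material
9 | ethyl 4-(tert-butyldimethylsilyloxy)-2-(diethoxyphosphoryl)butanoate (racemic) | CCOC(=O)C(CCO[Si](C)(C)C(C)(C)C)P(=O)(OCC)OCC | intermediate
10 | ethyl (9(11)E,12E)-15-(tert-butyldimethylsilyloxy)labda-7,9(11),12-trien-16-oate | CC1(C)CCC[C@@]2(C)[C@H]1CC=C(C)/C2=C\C=C(/CCO[Si](C)(C)C(C)(C)C)C(=O)OCC | intermediate
11 | (9(11)E,12E)-15-(tert-butyldimethylsilyloxy)labda-7,9(11),12-trien-16-ol | CC1(C)CCC[C@@]2(C)[C@H]1CC=C(C)/C2=C\C=C(/CCO[Si](C)(C)C(C)(C)C)CO | intermediate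
12 | (12S,13S)-12,13-epoxy-15-(tert-butyldimethylsilyloxy)labda-7,9(11)-dien-16-ol | CC1(C)CCC[C@@]2(C)[C@H]1CC=C(C)/C2=C\[C@@H]3O[C@@]3(CCO[Si](C)(C)C(C)(C)C)CO | intermediate
13 | 9α,13-epoxy-15-(tert-butyldimethylsilyloxy)labda-7,11-dien-16-ol | CC1(C)CCC[C@@]2(C)[C@H]1CC=C(C)[C@]21C=C[C@](CCO[Si](C)(C)C(C)(C)C)(CO)O1 | intermediate
14 | (13S)-9α,13-epoxy-15-(tert-butyldimethylsilyloxy)labd-7-en-16-ol | CC1(C)CCC[C@@]2(C)[C@H]1CC=C(C)[C@]21CC[C@](CCO[Si](C)(C)C(C)(C)C)(CO)O1 | intermediate
15 | 7α,8α:9α,13-diepoxy-15-(tert-butyldimethylsilyloxy)labdan-16-ol | CC1(C)CCC[C@@]2(C)[C@H]1C[C@H]3O[C@@]3(C)[C@]21CC[C@](CCO[Si](C)(C)C(C)(C)C)(CO)O1 | intermediate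
16 | 9α,13-epoxylabdane-7α,8β,15,16-tetraol | CC1(C)CCC[C@@]2(C)[C@H]1C[C@@H](O)[C@](C)(O)[C@]21CC[C@](CCO)(CO)O1 | intermediate
17 | 9α,13-epoxy-7α,8β,16-trihydroxylabdan-15-al | CC1(C)CCC[C@@]2(C)[C@H]1C[C@@H](O)[C@](C)(O)[C@]21CC[C@](CC=O)(CO)O1 | intermediate
18 | 9α,13:15,16-diepoxylabdane-7α,8β,15-triol (lactol, anomers) | CC1(C)CCC[C@@]2(C)[C@H]1C[C@@H](O)[C@](C)(O)[C@]21CC[C@]2(COC(O)C2)O1 | intermediate
19 | (13S)-9α,13-epoxy-7α,8β-dihydroxylabdan-16,15-olide | CC1(C)CCC[C@@]2(C)[C@H]1C[C@@H](O)[C@](C)(O)[C@]21CC[C@]2(COC(=O)C2)O1 | intermediate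
20 | (13S)-9α,13-epoxy-8β-hydroxy-7-oxolabdan-16,15-olide (CNP0208728.2) | CC1(C)CCC[C@@]2(C)[C@H]1CC(=O)[C@](C)(O)[C@]21CC[C@]2(COC(=O)C2)O1 | target

**Step count and risks**

Total step count: 13. Longest linear sequence: 12 (steps 1–3 and 5–13).

Steps most likely to fail:

Step 8. The oxirane may ionise without re-closing at C9. Possible processes are proton loss from C6 or C17 of the pentadienyl cation, a 1,2-shift of a C13 arm to C12, six-ring closure through the C16 hydroxyl, or attack on the β face of C9.
- The fallback sets out from 12. Palladium(0)-catalysed formate hydrogenolysis of the alkenyl oxirane (Pd2(dba)3, PBu3, HCO2H–Et3N, THF) delivers hydride to allylic C12 and should give (13S)-15-(tert-butyldimethylsilyloxy)labda-7,9(11)-diene-13,16-diol F1.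
- Catalytic camphorsulfonic acid in CH2Cl2 at −20 °C then protonates the diene at C11. The tertiary 13-OH captures the C9 allyl cation on the α face (acid-catalysed hydroalkoxylation of a 1,3-diene).
- This comes back to the route at 14.

Step 3. The lactol may be drained by acetal self-condensation, by elimination towards C17, or by polymerisation of the dienal under acid.
- The fallback sets out from 4. Palladium(0)-catalysed 1,4-elimination of the tertiary allylic carboxylate (Pd(PPh3)4, Et3N, THF, reflux, Tsuji–Trost-type ionisation and β-hydride loss from C7) should open the butenolide to (9(11)E)-13,14,15,16-tetranorlabda-7,9(11)-dien-12-oic acid F2.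
- LiAlH4 reduces it to (9(11)E)-13,14,15,16-tetranorlabda-7,9(11)-dien-12-ol F3, and MnO2 oxidises the allylic alcohol.
- This comes back to the route at 6.

Step 11. The developing C8 cation may lose H-17 to give an allylic alcohol, or accept a hydride from C7 to give the 8-H ketone, instead of being captured by water on the hindered β face.
- The fallback sets out from 14. NBS in aqueous THF forms the α-bromonium ion, which water opens at C8 in the trans-diaxial sense to give 7α-bromo-9α,13-epoxy-15-(tert-butyldimethylsilyloxy)labdane-8β,16-diol F4.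
- K2CO3 in MeOH closes it to 7β,8β:9α,13-diepoxy-15-(tert-butyldimethylsilyloxy)labdan-16-ol F5, in which the C8–O bond already has the final configuration.
- Dilute aqueous HClO4 in THF then opens this epoxide at secondary C7 from the α face (again diaxial, with no C8 cation needed) and removes the silyl group.
- This comes back to the route at 16.

**Further compounds**

F1 | step 8 | (13S)-15-(tert-butyldimethylsilyloxy)labda-7,9(11)-diene-13,16-diol | CC1(C)CCC[C@@]2(C)[C@H]1CC=C(C)/C2=C\C[C@](O)(CCO[Si](C)(C)C(C)(C)C)CO
F2 | step 3 | (9(11)E)-13,14,15,16-tetranorlabda-7,9(11)-dien-12-oic acid | CC1(C)CCC[C@@]2(C)[C@H]1CC=C(C)/C2=C\C(=O)O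
F3 | step 3 | (9(11)E)-13,14,15,16-tetranorlabda-7,9(11)-dien-12-ol | CC1(C)CCC[C@@]2(C)[C@H]1CC=C(C)/C2=C\CO
F4 | step 11 | 7α-bromo-9α,13-epoxy-15-(tert-butyldimethylsilyloxy)labdane-8β,16-diol | CC1(C)CCC[C@@]2(C)[C@H]1C[C@@H](Br)[C@](C)(O)[C@]21CC[C@](CCO[Si](C)(C)C(C)(C)C)(CO)O1
F5 | step 11 | 7β,8β:9α,13-diepoxy-15-(tert-butyldimethylsilyloxy)labdan-16-ol | CC1(C)CCC[C@@]2(C)[C@H]1C[C@@H]3O[C@]3(C)[C@]21CC[C@](CCO[Si](C)(C)C(C)(C)C)(CO)O1
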